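(The runs stem from a simulated flask for substances that don't exist, and the scatter is random.)

I began with the end state.

| flask | starting material | protic impurity | remark | time |
|---|---|---|---|---|
| alder | 0.067 M (in portions, 4) | 0.050 M | run made earlier; portions every 30 min |  |
| larch | 0.15 M (in portions, 4) | 0.050 M | run made earlier; portions every 30 min |  |
| flask | 0.10 M (in portions, 4) | 0.0500 M | the portions of starting material follow each other after 30 min, the first at the start | 4.0 h |

The flask holds less protic impurity than starting material. If the two react one to one, the impurity in the flask is the limiting reagent, and I named its share of the charge, protic impurity charged over starting material charged, the impurity toll: 50.0% here. So I turned to the earlier runs to test the toll.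

| run | time / h | starting material / % | target / % |
|---|---|---|---|
| alder | 0.200 | 5 | 0 |
| alder | 0.333 | 2 | 0 |
| alder | 0.500 | 6 | 3 |
| alder | 0.833 | 6 | 2 |
| alder | 1.33 | 16 | 3 |
| alder | 2.50 | 14 | 1 |
| larch | 0.167 | 11 | 2 |
| larch | 0.500 | 3 | 2 |
| larch | 0.833 | 14 | 2 |
| larch | 1.33 | 22 | 4 |
| larch | 2.00 | 30 | 5 |
| larch | 2.50 | 24 | 3 |

(standard deviation of a reading: 2 percentage points)

In alder the toll is 74.6%, yet starting material read 14% at 2.50 h, below the 25.4% that the toll leaves. In larch the toll leaves 66.7%, and the reading was 24%. So in both runs a second loss ran beside the toll, and by these readings it took more in larch, the larger charge, than in alder. But is the toll paid in time? Alder's first portion, a quarter of the charge, read 5% at 0.200 h, a pseudo-first-order rate of about 8.05 h⁻¹. That half-life of 5.17 min, read for the first portion with the impurity as charged, is shorter than the interval of 30 min, and in the flask the last portion enters at 1.50 h, before 4.0 h. I therefore committed, for the flask at 4.0 h, to a loss to the impurity equal to the toll, with conversion above it.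

- which holds at 4.0 h: what has brought the reaction to rest, or that it has not come to rest (all of the starting material has reacted / forward and back rates have come level / it is still moving)
- share of the starting material used up at 4.0 h
- target at 4.0 h, in percent of the starting material charged

- the analysis behind the earlier runs scatters by 2 percentage points, standard deviation
- the reaction counts as stopped when no species that holds the starting material changes by six tenths of a point or more over the second half of the time

The forecast said it is still moving, with conversion 78% and target 6%; its ground for the first was: “The decay is still about 4 points/h, so it has not stopped”.

The flask gave it is still moving, with conversion 83.7% and target 1.93%.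

    starting material + protic impurity → quenched substrate (k = 2.11 L mol⁻¹ min⁻¹)
    starting material ⇌ intermediate (K = 0.360, k = 0.468 min⁻¹)
    2 starting material → homo dimer (k = 0.127 L mol⁻¹ min⁻¹)
    target → over-reaction product (k = 0.00346 min⁻¹)
    intermediate ⇌ target (K = 0.330, k = 0.115 min⁻¹)

In the flask, quenched substrate stood at 50.0% at 4.00 h, level with the toll, and the half-life of starting material by the quenching step, 0.11 h as charged, had become 61 d with 0.0075% of the protic impurity left. In the neighbour flask charged with 0.060 M of starting material, the toll is 83.3%, and at 4.00 h, with 2.7% of its protic impurity unreacted, quenched substrate stood at 81.1%.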